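# The target by Danheiser benzannulation around C3a: synthesis plan

## The problem

The target (29) is a 2,3-trans-2,3-diaryl-2,3-dihydrobenzofuran. Ring A (the benzo ring, C3a to C7a) is fused to the dihydrofuran through C3a and C7a and carries a hydroxyl on C4 and a formyl group on C6. C2 bears a 4-hydroxyphenyl group and C3 a 3,5-dihydroxyphenyl group. The only stereocenters are C2 and C3, both S and trans to each other, and they are not of equal weight. C2 is a benzylic ether carbon with a para oxygen on its aryl group, so the O1–C2 bond ionises easily. C2 can therefore be set last, trans to C3, under the control of C3. C3 is a triarylmethane-type carbon with no such pathway; it must be made as one enantiomer and then kept.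

C3 is also the most crowded carbon, and the ring A carbon it joins (C3a) lies between two oxygenated carbons. A late C3–C3a bond or an aromatic substitution on a finished ring A is therefore unattractive. The finished molecule tolerates little:

- The O1–C2 bond opens with Lewis and Brønsted acids, and with base once the para hydroxyl is free (para-quinone methide).
- The aldehyde and the four phenols are sensitive.
- The C3–H bond is doubly benzylic.

This is why the end game uses silyl ethers and fluoride rather than aryl methyl ethers.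

The feature that opens the route is the substitution pattern of ring A: oxygens on C4 and C7a on both sides of C3a, the formyl carbon on C6 para to C3a, hydrogens on C5 and C7. This is the pattern of a resorcinol monosilyl ether formed from a 3-substituted cyclobutenone and a siloxyalkyne. Because ring A is locally symmetric about the C3a–C6 axis, either of its oxygens can become O1.

## Retrosynthesis

**Unmasking.** The four aryl O–Si bonds of aldehyde 28 are cut last, and the formyl group is traced to the hydroxymethyl group of alcohol 27. Fluoride in buffered medium is the mildest reagent the O1–C2 bond and the aldehyde can meet. A Lewis-acidic dealkylation of methyl ethers would attack the same bond that makes the target fragile. Oxidising 27 while every phenol is still silylated avoids exposing free polyphenols to an oxidant. The forward steps only need to distinguish one primary alkyl silyl ether (acid-labile) from four aryl silyl ethers (fluoride-labile).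

**O1–C2.** Cutting this bond in 27 leads to phenol 25, an open chain with a benzylic triethylsilyl ether on the future C2 and a free ring A hydroxyl. Closure through the para-oxygen-stabilised benzylic cation is preferred to an SN2 closure because it does not depend on the C2 configuration of 25. The C3 substituent steers the phenol to the trans face, and reversible ionisation corrects any cis product. Only C3 has to be stereodefined in everything that precedes.

**Ring A (key disconnection).** Ring A of 25 is cut at C3a–C7a, C7–C7a and C4–C5 into siloxyalkyne 15 and cyclobutenone 20. Against an arylation of a preformed, doubly ortho-oxygenated arene at C3a, this places C3 on an alkyne carbon that becomes C3a, so the crowded C3–C3a bond never has to be made on an arene. The oxygen pattern and the para hydroxymethyl carbon follow from the mechanism, not from directing effects. In 25 the free hydroxyl is the oxygen that becomes O1 (on the future C7a), and the silylated oxygen becomes the C4 oxygen. Before the furan ring exists the two are related by the symmetry of ring A, so the annulation need not distinguish them. Cyclobutenone 20 has four carbons and no stereocenter. Alkyne 15 holds all the stereochemistry on an open chain. The forward step must be neutral and tolerate five silyl ethers.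

**O–C(sp).** The siloxy group of 15 is removed to give terminal alkyne 12. Oxidising the acetylide of 12 to ynolate 14 and silylating on oxygen is the shortest way from an alkyne to a siloxyalkyne, and it adds the future C4 oxygen without an ester homologation. The base must not touch the benzylic, propargylic C3–H.

**C2–C3.** Cutting this bond in alcohol 11 (the precursor of 12) gives propargylic mesylate 7 and aldehyde 9. An allenylzinc addition transfers the carbinol configuration of 7 to C3. It also gives the anti C2 alcohol, though C2 is re-set later. Opening a stilbene oxide with an acetylide was rejected: it would attack the wrong, para-oxygenated benzylic carbon.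

**C3–C(alkyne).** Mesylate 7 comes from propargylic alcohol 6, and 6 from alkynol 5, made by catalytic enantioselective addition of ethynyltrimethylsilane 3 to aldehyde 2. This is the single enantioselective step of the route. Aldehydes 2 and 9 are the triisopropylsilyl ethers of 3,5-dihydroxybenzaldehyde 1 and 4-hydroxybenzaldehyde 8.

**Cyclobutenone.** Cyclobutenone 20 is cut across the four-membered ring into silyl propargyl ether 16 and dichloroketene 18 (from trichloroacetyl chloride 17), by way of dichlorocyclobutenone 19. The [2+2] regiochemistry places the siloxymethyl group on C3 of the cyclobutenone, which becomes C6 of ring A.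

## Roads not taken

**Alternative 1: aryne insertion into a stilbene oxide.** The cut is at O1–C7a and C3–C3a. In the forward step CsF would release an aryne from 5-(1,3-dioxolan-2-yl)-3-methoxy-2-(trimethylsilyl)phenyl triflate A3. The oxygen of trans-epoxide A2 would attack the aryne carbon that becomes C7a, and the aryl anion at C3a would capture C3 as the C3–O bond breaks, giving dihydrobenzofuran A1.

- Merits: ring A is bought, both stereocenters come from one asymmetric epoxidation of an (E)-stilbene, and the dihydrofuran closes in the same step. On paper it is the shortest road, and in step count it is better than the chosen plan.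
- Weak points:
  - Formal insertion of an aryne into a C–O bond of a 2,3-diaryl oxirane has little precedent.
  - After O-arylation the oxonium can open at either benzylic carbon. The triflate on the C2 aryl group disfavours C2, but the meta-dimethoxyphenyl ring at C3 stabilises charge poorly as well, so Meinwald-type hydride or aryl shifts to carbonyl compounds compete.
  - The stereochemical course at C3 (tight collapse or open cation) is not secured.
  - The aryl triflate must later become a phenol, and the methyl ethers must be cleaved with a Lewis acid beside the labile O1–C2 bond.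
- Set against it by the chosen plan: three of its four C–C and C–O constructions are standard, ring A regiochemistry is fixed by mechanism, and the end uses fluoride only.

**Alternative 2: conjunctive cross-coupling.** The cut is at the C2–aryl bond and at C3–C3a; no ring closes. The ate complex from (E)-alkenyl boronate A4 and 4-methoxyphenyllithium A5 would react with ring A aryl triflate A6 under Pd(OAc)2 and a MandyPhos-type diphosphine. The anisyl group would migrate from boron to C2 while palladium delivers C3a to C3, giving anti boronate A7.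

- Merits: both stereocenters are set in one catalytic enantioselective step from achiral arenes, and C2 is then fixed by stereospecific C–B oxidation. In how stereochemistry is bought, this road is better than the chosen plan.
- Weak points:
  - A β-aryl alkenyl boronate with an aryl migrating group lies at the edge of the known scope, and direct Suzuki–Miyaura coupling competes.
  - A6 is an electrophile substituted at both ortho positions.
  - After the key step the route still needs oxidation of boron, an intramolecular C–O coupling of a hindered secondary benzylic alcohol with an aryl chloride (β-hydride elimination to the ketone threatens), acetal removal, and cleavage of four methyl ethers with a Lewis acid.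
- Set against it by the chosen plan: ring A emerges with the free phenol needed for closure, the closure corrects C2 by itself, and the deprotection is harmless.

**Alternative 3: fused 2-pyrone Diels–Alder with loss of CO2.** The cut is at the ring A bonds C3a–C4 and C5–C6. Furo-fused pyrone A8 would react thermally with ethoxyethyne A9 across pyrone C3 and C6, and the adduct would lose CO2 to give aldehyde A10.

- Merits: like the chosen plan it builds ring A regiospecifically without aromatic substitution. The formyl group and the whole dihydrofuran with both stereocenters are already present, so the end game is shorter, and the loss of CO2 makes the step irreversible. In these respects it is as good or better.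
- Weak points:
  - The difficulty moves into A8, a trans-2,3-diaryl dihydrofuropyranone whose enantioselective synthesis is a problem of the same size as the target's heterocycle.
  - In A8 the O1–C2 bond has a vinylogous acyloxy leaving group, and C3 sits on the reacting diene during prolonged heating.
  - 4-Oxygenated 2-pyranones are sluggish dienes, and A9 fragments to ketene near the temperatures needed.
  - The ethyl and methyl ethers again require a Lewis acid at the end.
- Set against it by the chosen plan: the stereocenters stay on an open chain away from the reacting π systems, both annulation partners are reached by known steps, and the deprotection uses fluoride.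

Key step: step 11

Assumption: in the zinc–ProPhenol alkynylation (step 2) the (S,S)-ligand is taken as the antipode that delivers the alkynyl group to the Si face of the aryl aldehyde. The sense is to be confirmed on alcohol 6 before scale-up, and the (R,R)-ligand is used instead, with no other change, if it proves opposite.

## Route

Step 1
Reactants: 1 3,5-dihydroxybenzaldehyde
Product: 2 3,5-bis(triisopropylsiloxy)benzaldehyde
Conditions: TIPSCl (2.4 equiv), imidazole, DMF, rt
Reagents that add atoms: triisopropylsilyl chloride, CC(C)[Si](Cl)(C(C)C)C(C)C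
Why: Standard silylation of phenols; aryl triisopropylsilyl ethers should withstand organozinc reagents, amide bases, heat and mild acid and leave with fluoride, so that no Lewis acid is needed near the finished dihydrobenzofuran.

Step 2
Reactants: 2 3,5-bis(triisopropylsiloxy)benzaldehyde; 3 ethynyltrimethylsilane
Product: 5 (1R)-1-[3,5-bis(triisopropylsiloxy)phenyl]-3-(trimethylsilyl)prop-2-yn-1-ol, via methyl[(trimethylsilyl)ethynyl]zinc 4 (not isolated)
Conditions: Me2Zn (3 equiv), (S,S)-ProPhenol (10 mol %), Ph3PO (20 mol %), toluene, 4 °C; aq NH4Cl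
Reagents that add atoms: none
Why: Zinc–ProPhenol catalysed enantioselective alkynylation of an aryl aldehyde: the dinuclear zinc catalyst holds the aldehyde and alkynylzinc 4 on neighbouring zinc atoms and delivers the alkynyl group to the Si face. This sets the carbinol center (R, because the silylalkynyl group outranks the aryl group), whose configuration is later transferred to C3.

Step 3
Reactants: 5 (1R)-1-[3,5-bis(triisopropylsiloxy)phenyl]-3-(trimethylsilyl)prop-2-yn-1-ol
Product: 6 (1S)-1-[3,5-bis(triisopropylsiloxy)phenyl]prop-2-yn-1-ol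
Conditions: K2CO3 (0.2 equiv), MeOH–THF, 0 °C, short reaction time
Reagents that add atoms: none
Why: Base-catalysed methanolysis of the alkynyl C–Si bond, which should be much faster at 0 °C than attack on the hindered aryl triisopropylsilyl ethers. No bond to the stereocenter is touched; the descriptor changes from R to S only because ethynyl ranks below aryl.

Step 4
Reactants: 6 (1S)-1-[3,5-bis(triisopropylsiloxy)phenyl]prop-2-yn-1-ol
Product: 7 (1S)-1-[3,5-bis(triisopropylsiloxy)phenyl]prop-2-yn-1-yl methanesulfonate
Conditions: MsCl, Et3N, CH2Cl2, −78 to −40 °C; cold aqueous work-up, used at once without chromatography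
Reagents that add atoms: methanesulfonyl chloride, CS(=O)(=O)Cl
Why: Sulfonylation of a secondary propargylic alcohol with retention at carbon. The two meta oxygens do not stabilise a benzylic cation, so the mesylate should keep its configuration if kept cold and used directly.

Step 5
Reactants: 8 4-hydroxybenzaldehyde
Product: 9 4-(triisopropylsiloxy)benzaldehyde
Conditions: TIPSCl (1.2 equiv), imidazole, DMF, rt
Reagents that add atoms: triisopropylsilyl chloride, CC(C)[Si](Cl)(C(C)C)C(C)C
Why: Standard phenol silylation; the para siloxy group is still a good enough donor to stabilise the benzylic cation needed in step 12.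

Step 6
Reactants: 7 (1S)-1-[3,5-bis(triisopropylsiloxy)phenyl]prop-2-yn-1-yl methanesulfonate; 9 4-(triisopropylsiloxy)benzaldehyde
Product: 11 (1S,2R)-2-[3,5-bis(triisopropylsiloxy)phenyl]-1-[4-(triisopropylsiloxy)phenyl]but-3-yn-1-ol, via (P)-allenyl(ethyl)zinc 10 (not isolated)
Conditions: Pd(PPh3)4 (5 mol %), Et2Zn (3 equiv), THF, −78 to −20 °C; aq NH4Cl
Reagents that add atoms: none
Why: Marshall propargylation: zerovalent palladium displaces the mesylate anti (SN2'), Et2Zn transmetallates with retention to allenylzinc 10, and 10 adds to the aldehyde through a closed SE2' transition state. The net inversion at the former carbinol carbon gives C3 in the configuration of the target (R here only because ethynyl ranks below aryl). The chair-like transition state with the aldehyde aryl group away from the allenyl substituent gives the anti C2 alcohol, whose configuration is not needed later.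

Step 7
Reactants: 11 (1S,2R)-2-[3,5-bis(triisopropylsiloxy)phenyl]-1-[4-(triisopropylsiloxy)phenyl]but-3-yn-1-ol
Product: 12 triethyl{[(1S,2R)-2-[3,5-bis(triisopropylsiloxy)phenyl]-1-[4-(triisopropylsiloxy)phenyl]but-3-yn-1-yl]oxy}silane
Conditions: TESOTf, 2,6-lutidine, CH2Cl2, −78 to 0 °C
Reagents that add atoms: triethylsilyl trifluoromethanesulfonate, CC[Si](CC)(CC)OS(=O)(=O)C(F)(F)F
Why: Silylation of a hindered secondary benzylic alcohol with the silyl triflate. The triethylsilyl ether removes the only protic site before the ynolate chemistry and the benzannulation, and is the most acid-labile group for step 12.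

Step 8
Reactants: 12 triethyl{[(1S,2R)-2-[3,5-bis(triisopropylsiloxy)phenyl]-1-[4-(triisopropylsiloxy)phenyl]but-3-yn-1-yl]oxy}silane
Product: 15 triethyl{[(1S,2S)-2-[3,5-bis(triisopropylsiloxy)phenyl]-1-[4-(triisopropylsiloxy)phenyl]-4-(triisopropylsiloxy)but-3-yn-1-yl]oxy}silane, via lithium acetylide 13 (not isolated), via lithium ynolate 14 (not isolated)
Conditions: LiN(SiMe3)2 (2.1 equiv in all), t-BuOOH (anhydrous, 1.05 equiv), THF, −78 to 0 °C; then TIPSOTf, −78 to 0 °C
Reagents that add atoms: tert-butyl hydroperoxide, CC(C)(C)OO; triisopropylsilyl trifluoromethanesulfonate, CC(C)[Si](OS(=O)(=O)C(F)(F)F)(C(C)C)C(C)C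
Why: Electrophilic oxygenation of acetylide 13 by lithium tert-butyl peroxide gives ynolate 14, which the bulky silyl triflate traps on oxygen; this is the known route from terminal alkynes to triisopropylsiloxyalkynes. The amide base is used in place of an alkyllithium so that the benzylic, propargylic C3–H is not removed. The descriptor at C3 changes to S by priority only.

Step 9
Reactants: 16 tert-butyldimethyl(prop-2-yn-1-yloxy)silane; 17 trichloroacetyl chloride
Product: 19 3-{[(tert-butyldimethylsilyl)oxy]methyl}-4,4-dichlorocyclobut-2-en-1-one, via dichloroketene 18 (not isolated)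
Conditions: Zn(Cu), Et2O–DME, rt, slow addition of 17
Reagents that add atoms: none
Why: [2+2] cycloaddition of dichloroketene 18, made in the flask by zinc dechlorination of 17, to a terminal alkyne. The ketene carbonyl carbon bonds to the unsubstituted alkyne carbon, which puts the siloxymethyl group on C3; DME ties up ZnCl2 and protects the silyl ether.

Step 10
Reactants: 19 3-{[(tert-butyldimethylsilyl)oxy]methyl}-4,4-dichlorocyclobut-2-en-1-one
Product: 20 3-{[(tert-butyldimethylsilyl)oxy]methyl}cyclobut-2-en-1-one
Conditions: Zn dust, AcOH, TMEDA, EtOH, 0 °C to rt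
Reagents that add atoms: none
Why: Reductive removal of both α-chlorines by zinc in buffered acetic acid, the standard second step of the dichloroketene route to cyclobutenones; the amine buffer should keep the silyl ether and the strained enone intact.

Step 11
Reactants: 15 triethyl{[(1S,2S)-2-[3,5-bis(triisopropylsiloxy)phenyl]-1-[4-(triisopropylsiloxy)phenyl]-4-(triisopropylsiloxy)but-3-yn-1-yl]oxy}silane; 20 3-{[(tert-butyldimethylsilyl)oxy]methyl}cyclobut-2-en-1-one
Product: 25 2-[(1S,2S)-1-[3,5-bis(triisopropylsiloxy)phenyl]-2-(triethylsiloxy)-2-[4-(triisopropylsiloxy)phenyl]ethyl]-5-{[(tert-butyldimethylsilyl)oxy]methyl}-3-(triisopropylsiloxy)phenol, via vinylketene 21 (not isolated), via alkenylcyclobutenone 22 (not isolated), via dienylketene 23 (not isolated), via cyclohexadienone 24 (not isolated)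
Conditions: 15 (1.0 equiv), 20 (1.3 equiv, in portions), toluene, 80 °C then 110 °C, argon
Reagents that add atoms: none
Why: Heat opens 20 by 4π electrocyclic cleavage to vinylketene 21. The nucleophilic carbon of 15 that carries the side chain attacks the ketene carbonyl carbon and the siloxy-bearing carbon bonds to the ketene α-carbon, a [2+2] whose regiochemistry is fixed by the polarisation of the siloxyalkyne, giving 22 (C3a–C7a and C4–C5 formed). Cyclobutenone 22 opens (4π) to dienylketene 23; the isomer with the alkenyl group cis to the ketene closes ring A by 6π electrocyclisation (C7–C7a formed) to dienone 24, which tautomerises to phenol 25, while the other isomer reverts through 22. The closest known reaction type is the Danheiser benzannulation of 3-substituted cyclobutenones with triisopropylsiloxyalkynes, which gives resorcinol monosilyl ethers with the alkyne substituent between the two oxygens and the cyclobutenone substituent para to it. No stereocenter is formed: the ring carbon stereocenter of 22 disappears on opening, and C2 and C3 are spectators because the conditions are neutral and free of acid, base and metal. The only selectivity needed is the [2+2] regiochemistry. Which oxygen emerges free is immaterial, since the two are equivalent until the furan ring closes and the free one then becomes O1. The branched alkyne terminus should slow the [2+2], which is why the cheap cyclobutenone is used in excess and added in portions to keep the ketene concentration low.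

Step 12
Reactants: 25 2-[(1S,2S)-1-[3,5-bis(triisopropylsiloxy)phenyl]-2-(triethylsiloxy)-2-[4-(triisopropylsiloxy)phenyl]ethyl]-5-{[(tert-butyldimethylsilyl)oxy]methyl}-3-(triisopropylsiloxy)phenol
Product: 27 [(2S,3S)-3-[3,5-bis(triisopropylsiloxy)phenyl]-4-(triisopropylsiloxy)-2-[4-(triisopropylsiloxy)phenyl]-2,3-dihydro-1-benzofuran-6-yl]methanol, via cyclised silyl ether 26 (not isolated)
Conditions: CSA (0.2 equiv), CH2Cl2, 0 °C to rt; then MeOH, rt
Reagents that add atoms: none
Why: Acid-mediated cyclisation of a 2-(2-hydroxyaryl)-1,2-diarylethanol derivative: the benzylic triethylsilyl ether ionises to a cation stabilised by the para-siloxyphenyl group, and the ring A phenol closes the five-membered ring at O1–C2 on the face away from the C3 aryl group. C2 is thus set trans under control of C3, and reversible ionisation drains any cis isomer to trans. Methanol then cleaves the primary tert-butyldimethylsilyl ether of 26, which is far more acid-labile than the aryl triisopropylsilyl ethers.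

Step 13
Reactants: 27 [(2S,3S)-3-[3,5-bis(triisopropylsiloxy)phenyl]-4-(triisopropylsiloxy)-2-[4-(triisopropylsiloxy)phenyl]-2,3-dihydro-1-benzofuran-6-yl]methanol
Product: 28 (2S,3S)-3-[3,5-bis(triisopropylsiloxy)phenyl]-4-(triisopropylsiloxy)-2-[4-(triisopropylsiloxy)phenyl]-2,3-dihydro-1-benzofuran-6-carbaldehyde
Conditions: MnO2 (activated, excess), CH2Cl2, rt
Reagents that add atoms: none
Why: Selective oxidation of a benzylic alcohol to the aldehyde by MnO2 under neutral conditions; all phenols are still silylated, so no electron-rich free phenol is exposed to the oxidant.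

Step 14
Reactants: 28 (2S,3S)-3-[3,5-bis(triisopropylsiloxy)phenyl]-4-(triisopropylsiloxy)-2-[4-(triisopropylsiloxy)phenyl]-2,3-dihydro-1-benzofuran-6-carbaldehyde
Product: 29 (2S,3S)-3-(3,5-dihydroxyphenyl)-4-hydroxy-2-(4-hydroxyphenyl)-2,3-dihydro-1-benzofuran-6-carbaldehyde
Conditions: Bu4NF (5 equiv), AcOH (5 equiv), THF, 0 °C to rt
Reagents that add atoms: none
Why: Fluoride cleaves the four aryl silyl ethers. Acetic acid keeps the phenoxide concentration low, so the aldehyde and the O1–C2 bond (which strong base could open to a para-quinone methide) are not endangered, and the trans isomer is the thermodynamic one in any case.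

## Compound list

1 | 3,5-dihydroxybenzaldehyde | O=Cc1cc(O)cc(O)c1 | starting material
2 | 3,5-bis(triisopropylsiloxy)benzaldehyde | O=Cc1cc(O[Si](C(C)C)(C(C)C)C(C)C)cc(O[Si](C(C)C)(C(C)C)C(C)C)c1 | intermediate
3 | ethynyltrimethylsilane | C#C[Si](C)(C)C | starting material
4 | methyl[(trimethylsilyl)ethynyl]zinc (not isolated) | C[Zn]C#C[Si](C)(C)C | intermediate
5 | (1R)-1-[3,5-bis(triisopropylsiloxy)phenyl]-3-(trimethylsilyl)prop-2-yn-1-ol | O[C@@H](C#C[Si](C)(C)C)c1cc(O[Si](C(C)C)(C(C)C)C(C)C)cc(O[Si](C(C)C)(C(C)C)C(C)C)c1 | intermediate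
6 | (1S)-1-[3,5-bis(triisopropylsiloxy)phenyl]prop-2-yn-1-ol | O[C@@H](C#C)c1cc(O[Si](C(C)C)(C(C)C)C(C)C)cc(O[Si](C(C)C)(C(C)C)C(C)C)c1 | intermediate
7 | (1S)-1-[3,5-bis(triisopropylsiloxy)phenyl]prop-2-yn-1-yl methanesulfonate | CS(=O)(=O)O[C@@H](C#C)c1cc(O[Si](C(C)C)(C(C)C)C(C)C)cc(O[Si](C(C)C)(C(C)C)C(C)C)c1 | intermediate
8 | 4-hydroxybenzaldehyde | O=Cc1ccc(O)cc1 | starting material
9 | 4-(triisopropylsiloxy)benzaldehyde | O=Cc1ccc(O[Si](C(C)C)(C(C)C)C(C)C)cc1 | intermediate
10 | (P)-{3-[3,5-bis(triisopropylsiloxy)phenyl]propa-1,2-dien-1-yl}(ethyl)zinc (not isolated) | CC[Zn]C([H])=[C@@]=C([H])c1cc(O[Si](C(C)C)(C(C)C)C(C)C)cc(O[Si](C(C)C)(C(C)C)C(C)C)c1 | intermediate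
11 | (1S,2R)-2-[3,5-bis(triisopropylsiloxy)phenyl]-1-[4-(triisopropylsiloxy)phenyl]but-3-yn-1-ol | O[C@H](c1ccc(O[Si](C(C)C)(C(C)C)C(C)C)cc1)[C@H](C#C)c1cc(O[Si](C(C)C)(C(C)C)C(C)C)cc(O[Si](C(C)C)(C(C)C)C(C)C)c1 | intermediate
12 | triethyl{[(1S,2R)-2-[3,5-bis(triisopropylsiloxy)phenyl]-1-[4-(triisopropylsiloxy)phenyl]but-3-yn-1-yl]oxy}silane | CC[Si](CC)(CC)O[C@H](c1ccc(O[Si](C(C)C)(C(C)C)C(C)C)cc1)[C@H](C#C)c1cc(O[Si](C(C)C)(C(C)C)C(C)C)cc(O[Si](C(C)C)(C(C)C)C(C)C)c1 | intermediate
13 | lithium acetylide of 12, side chain unchanged (not isolated) | CC[Si](CC)(CC)O[C@H](c1ccc(O[Si](C(C)C)(C(C)C)C(C)C)cc1)[C@H](C#C[Li])c1cc(O[Si](C(C)C)(C(C)C)C(C)C)cc(O[Si](C(C)C)(C(C)C)C(C)C)c1 | intermediate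
14 | lithium ynolate from 13, oxygen on the terminal alkyne carbon (not isolated) | CC[Si](CC)(CC)O[C@H](c1ccc(O[Si](C(C)C)(C(C)C)C(C)C)cc1)[C@H](C#CO[Li])c1cc(O[Si](C(C)C)(C(C)C)C(C)C)cc(O[Si](C(C)C)(C(C)C)C(C)C)c1 | intermediate
15 | triethyl{[(1S,2S)-2-[3,5-bis(triisopropylsiloxy)phenyl]-1-[4-(triisopropylsiloxy)phenyl]-4-(triisopropylsiloxy)but-3-yn-1-yl]oxy}silane | CC[Si](CC)(CC)O[C@H](c1ccc(O[Si](C(C)C)(C(C)C)C(C)C)cc1)[C@H](C#CO[Si](C(C)C)(C(C)C)C(C)C)c1cc(O[Si](C(C)C)(C(C)C)C(C)C)cc(O[Si](C(C)C)(C(C)C)C(C)C)c1 | intermediate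
16 | tert-butyldimethyl(prop-2-yn-1-yloxy)silane | C#CCO[Si](C)(C)C(C)(C)C | starting material
17 | trichloroacetyl chloride | ClC(=O)C(Cl)(Cl)Cl | starting material
18 | dichloroketene (not isolated) | ClC(Cl)=C=O | intermediate
19 | 3-{[(tert-butyldimethylsilyl)oxy]methyl}-4,4-dichlorocyclobut-2-en-1-one | O=C1C=C(CO[Si](C)(C)C(C)(C)C)C1(Cl)Cl | intermediate
20 | 3-{[(tert-butyldimethylsilyl)oxy]methyl}cyclobut-2-en-1-one | O=C1CC(CO[Si](C)(C)C(C)(C)C)=C1 | intermediate
21 | vinylketene 3-{[(tert-butyldimethylsilyl)oxy]methyl}buta-1,3-dien-1-one (not isolated) | O=C=CC(=C)CO[Si](C)(C)C(C)(C)C | intermediate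
22 | [2+2] adduct: cyclobut-2-en-1-one with the (1S,2S) side chain of 15 on C2, triisopropylsiloxy on C3 and a 3-[(tert-butyldimethylsilyl)oxy]prop-1-en-2-yl group on C4, both epimers at C4 (not isolated) | CC[Si](CC)(CC)O[C@H](c1ccc(O[Si](C(C)C)(C(C)C)C(C)C)cc1)[C@H](C1=C(O[Si](C(C)C)(C(C)C)C(C)C)C(C(=C)CO[Si](C)(C)C(C)(C)C)C1=O)c1cc(O[Si](C(C)C)(C(C)C)C(C)C)cc(O[Si](C(C)C)(C(C)C)C(C)C)c1 | intermediate
23 | dienylketene: hexa-1,3,5-trien-1-one with the (1S,2S) side chain on C2, triisopropylsiloxy on C3 and the siloxymethyl group on C5, C2 and C5 cis across the C3=C4 bond (not isolated) | CC[Si](CC)(CC)O[C@H](c1ccc(O[Si](C(C)C)(C(C)C)C(C)C)cc1)[C@H](C(=C=O)/C(O[Si](C(C)C)(C(C)C)C(C)C)=C\C(=C)CO[Si](C)(C)C(C)(C)C)c1cc(O[Si](C(C)C)(C(C)C)C(C)C)cc(O[Si](C(C)C)(C(C)C)C(C)C)c1 | intermediate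
24 | cyclohexa-2,4-dien-1-one with the (1S,2S) side chain on C2, triisopropylsiloxy on C3 and the siloxymethyl group on C5 (not isolated) | CC[Si](CC)(CC)O[C@H](c1ccc(O[Si](C(C)C)(C(C)C)C(C)C)cc1)[C@H](C1=C(O[Si](C(C)C)(C(C)C)C(C)C)C=C(CO[Si](C)(C)C(C)(C)C)CC1=O)c1cc(O[Si](C(C)C)(C(C)C)C(C)C)cc(O[Si](C(C)C)(C(C)C)C(C)C)c1 | intermediate
25 | 2-[(1S,2S)-1-[3,5-bis(triisopropylsiloxy)phenyl]-2-(triethylsiloxy)-2-[4-(triisopropylsiloxy)phenyl]ethyl]-5-{[(tert-butyldimethylsilyl)oxy]methyl}-3-(triisopropylsiloxy)phenol | CC[Si](CC)(CC)O[C@H](c1ccc(O[Si](C(C)C)(C(C)C)C(C)C)cc1)[C@H](c1c(O)cc(CO[Si](C)(C)C(C)(C)C)cc1O[Si](C(C)C)(C(C)C)C(C)C)c1cc(O[Si](C(C)C)(C(C)C)C(C)C)cc(O[Si](C(C)C)(C(C)C)C(C)C)c1 | intermediate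
26 | tert-butyl{[(2S,3S)-3-[3,5-bis(triisopropylsiloxy)phenyl]-4-(triisopropylsiloxy)-2-[4-(triisopropylsiloxy)phenyl]-2,3-dihydro-1-benzofuran-6-yl]methoxy}dimethylsilane (not isolated) | CC(C)(C)[Si](C)(C)OCc1cc(O[Si](C(C)C)(C(C)C)C(C)C)c2c(c1)O[C@H](c1ccc(O[Si](C(C)C)(C(C)C)C(C)C)cc1)[C@H]2c1cc(O[Si](C(C)C)(C(C)C)C(C)C)cc(O[Si](C(C)C)(C(C)C)C(C)C)c1 | intermediate
27 | [(2S,3S)-3-[3,5-bis(triisopropylsiloxy)phenyl]-4-(triisopropylsiloxy)-2-[4-(triisopropylsiloxy)phenyl]-2,3-dihydro-1-benzofuran-6-yl]methanol | OCc1cc(O[Si](C(C)C)(C(C)C)C(C)C)c2c(c1)O[C@H](c1ccc(O[Si](C(C)C)(C(C)C)C(C)C)cc1)[C@H]2c1cc(O[Si](C(C)C)(C(C)C)C(C)C)cc(O[Si](C(C)C)(C(C)C)C(C)C)c1 | intermediate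
28 | (2S,3S)-3-[3,5-bis(triisopropylsiloxy)phenyl]-4-(triisopropylsiloxy)-2-[4-(triisopropylsiloxy)phenyl]-2,3-dihydro-1-benzofuran-6-carbaldehyde | O=Cc1cc(O[Si](C(C)C)(C(C)C)C(C)C)c2c(c1)O[C@H](c1ccc(O[Si](C(C)C)(C(C)C)C(C)C)cc1)[C@H]2c1cc(O[Si](C(C)C)(C(C)C)C(C)C)cc(O[Si](C(C)C)(C(C)C)C(C)C)c1 | intermediate
29 | (2S,3S)-3-(3,5-dihydroxyphenyl)-4-hydroxy-2-(4-hydroxyphenyl)-2,3-dihydro-1-benzofuran-6-carbaldehyde | O=Cc1cc(O)c2c(c1)O[C@H](c1ccc(O)cc1)[C@H]2c1cc(O)cc(O)c1 | target

## Step count and risks

Total step count: 14. Longest linear sequence: 11 steps (steps 1, 2, 3, 4, 6, 7, 8, 11, 12, 13, 14). Steps 5, 9 and 10 are side branches.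

**Step 11 (key step).** The ketene–alkyne [2+2] may be slow at the branched alkyne terminus. Vinylketene 21 would then dimerise or acylate the phenol of 25, and on long heating the siloxyalkyne may undergo a 1,3-silyl shift. The fallback generates the same vinylketene photochemically at room temperature from a diazo ketone, in the presence of excess 15 and at a low steady concentration:

- Baylis–Hillman hydroxymethylation of methyl vinyl ketone with formaldehyde (DABCO) gives 3-(hydroxymethyl)but-3-en-2-one F1.
- TBSCl and imidazole give 3-{[(tert-butyldimethylsilyl)oxy]methyl}but-3-en-2-one F2.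
- Trifluoroacetylation of the methyl ketone (LiN(SiMe3)2, CF3CO2CH2CF3) gives 5-{[(tert-butyldimethylsilyl)oxy]methyl}-1,1,1-trifluorohex-5-ene-2,4-dione F3.
- Detrifluoroacetylative diazo transfer (MsN3, Et3N, water, MeCN) gives 1-diazo-3-{[(tert-butyldimethylsilyl)oxy]methyl}but-3-en-2-one F4.
- Irradiating F4 with 15 in 1,2-dichloroethane at room temperature triggers a Wolff rearrangement to 21, which enters the same cascade; brief warming completes the electrocyclisations.

The fallback sets out from 15 and returns to the route at 25.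

**Step 6.** Configuration may be lost by ionisation of the benzylic, propargylic mesylate before oxidative addition, or by equilibration of the aryl-conjugated allenylzinc 10 through its propargyl isomer; either erodes C3. The fallback abandons reliance on chirality transfer and purifies by resolution:

- Enantio-impure 11 is esterified with (S)-2-methoxy-2-phenylacetic acid (DCC, DMAP).
- This gives (1S,2R)-2-[3,5-bis(triisopropylsiloxy)phenyl]-1-[4-(triisopropylsiloxy)phenyl]but-3-yn-1-yl (2S)-2-methoxy-2-phenylacetate F5 and its diastereomer from the wrong enantiomer, (1R,2S)-2-[3,5-bis(triisopropylsiloxy)phenyl]-1-[4-(triisopropylsiloxy)phenyl]but-3-yn-1-yl (2S)-2-methoxy-2-phenylacetate F6.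
- The two are separated by chromatography or crystallisation.
- F5 is cleaved reductively (i-Bu2AlH, CH2Cl2, −78 °C), which spares the aryl silyl ethers.

The fallback sets out from 11 and returns at enantiopure 11.

**Step 8.** Oxygen transfer to the hindered acetylide may be incomplete, or competing deprotonation at the benzylic, propargylic C3–H may epimerise C3 or isomerise the alkyne to an allene. The fallback reaches the ynolate without a strongly basic acetylide:

- 12 is treated with PhI(OH)OTs (CH2Cl2, desiccant) to give phenyl{(3S,4S)-3-[3,5-bis(triisopropylsiloxy)phenyl]-4-(triethylsiloxy)-4-[4-(triisopropylsiloxy)phenyl]but-1-yn-1-yl}iodonium 4-methylbenzenesulfonate F7.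
- Catalytic CuOTf in acetonitrile collapses F7 to (3S,4S)-3-[3,5-bis(triisopropylsiloxy)phenyl]-4-(triethylsiloxy)-4-[4-(triisopropylsiloxy)phenyl]but-1-yn-1-yl 4-methylbenzenesulfonate F8.
- MeLi at −78 °C attacks sulfur and releases ynolate 14, which is silylated with TIPSOTf as in the main route.

The fallback sets out from 12 and returns at 14 and thus at 15.

**Step 12.** The C2 cation may lose the C3 proton to give a triarylethene, and reprotonation would erode C3. Trans selectivity may be incomplete, or the para silyl group may be lost early from the quinone-methide-like cation. The fallback closes the ring under nearly neutral conditions, as nature does: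

- Global desilylation of 25 with buffered fluoride gives 2-[(1S,2S)-1-(3,5-dihydroxyphenyl)-2-hydroxy-2-(4-hydroxyphenyl)ethyl]-5-(hydroxymethyl)benzene-1,3-diol F9.
- Gentle warming in aqueous acetonitrile dehydrates the 4-hydroxybenzylic alcohol to the para-quinone methide 4-[(2S)-2-[2,6-dihydroxy-4-(hydroxymethyl)phenyl]-2-(3,5-dihydroxyphenyl)ethylidene]cyclohexa-2,5-dien-1-one F10.
- Either of the two equivalent ring A phenols adds to F10 in a 1,6-fashion to give (2S,3S)-3-(3,5-dihydroxyphenyl)-6-(hydroxymethyl)-2-(4-hydroxyphenyl)-2,3-dihydro-1-benzofuran-4-ol F11, trans by equilibration.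
- Oxidation of the benzylic alcohol of F11 with MnO2 in acetone gives the aldehyde.

The fallback sets out from 25 and returns at 29.

## Further compounds

F1 | step 11 | 3-(hydroxymethyl)but-3-en-2-one | CC(=O)C(=C)CO
F2 | step 11 | 3-{[(tert-butyldimethylsilyl)oxy]methyl}but-3-en-2-one | CC(=O)C(=C)CO[Si](C)(C)C(C)(C)C
F3 | step 11 | 5-{[(tert-butyldimethylsilyl)oxy]methyl}-1,1,1-trifluorohex-5-ene-2,4-dione | O=C(CC(=O)C(=C)CO[Si](C)(C)C(C)(C)C)C(F)(F)F
F4 | step 11 | 1-diazo-3-{[(tert-butyldimethylsilyl)oxy]methyl}but-3-en-2-one | [N-]=[N+]=CC(=O)C(=C)CO[Si](C)(C)C(C)(C)C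
F5 | step 6 | (1S,2R)-2-[3,5-bis(triisopropylsiloxy)phenyl]-1-[4-(triisopropylsiloxy)phenyl]but-3-yn-1-yl (2S)-2-methoxy-2-phenylacetate | CO[C@H](C(=O)O[C@H](c1ccc(O[Si](C(C)C)(C(C)C)C(C)C)cc1)[C@H](C#C)c1cc(O[Si](C(C)C)(C(C)C)C(C)C)cc(O[Si](C(C)C)(C(C)C)C(C)C)c1)c1ccccc1
F6 | step 6 | (1R,2S)-2-[3,5-bis(triisopropylsiloxy)phenyl]-1-[4-(triisopropylsiloxy)phenyl]but-3-yn-1-yl (2S)-2-methoxy-2-phenylacetate | CO[C@H](C(=O)O[C@@H](c1ccc(O[Si](C(C)C)(C(C)C)C(C)C)cc1)[C@@H](C#C)c1cc(O[Si](C(C)C)(C(C)C)C(C)C)cc(O[Si](C(C)C)(C(C)C)C(C)C)c1)c1ccccc1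
F7 | step 8 | phenyl{(3S,4S)-3-[3,5-bis(triisopropylsiloxy)phenyl]-4-(triethylsiloxy)-4-[4-(triisopropylsiloxy)phenyl]but-1-yn-1-yl}iodonium 4-methylbenzenesulfonate | CC[Si](CC)(CC)O[C@H](c1ccc(O[Si](C(C)C)(C(C)C)C(C)C)cc1)[C@H](C#C[I+]c1ccccc1)c1cc(O[Si](C(C)C)(C(C)C)C(C)C)cc(O[Si](C(C)C)(C(C)C)C(C)C)c1.Cc1ccc(S(=O)(=O)[O-])cc1
F8 | step 8 | (3S,4S)-3-[3,5-bis(triisopropylsiloxy)phenyl]-4-(triethylsiloxy)-4-[4-(triisopropylsiloxy)phenyl]but-1-yn-1-yl 4-methylbenzenesulfonate | CC[Si](CC)(CC)O[C@H](c1ccc(O[Si](C(C)C)(C(C)C)C(C)C)cc1)[C@H](C#COS(=O)(=O)c1ccc(C)cc1)c1cc(O[Si](C(C)C)(C(C)C)C(C)C)cc(O[Si](C(C)C)(C(C)C)C(C)C)c1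
F9 | step 12 | 2-[(1S,2S)-1-(3,5-dihydroxyphenyl)-2-hydroxy-2-(4-hydroxyphenyl)ethyl]-5-(hydroxymethyl)benzene-1,3-diol | O[C@H](c1ccc(O)cc1)[C@H](c1c(O)cc(CO)cc1O)c1cc(O)cc(O)c1
F10 | step 12 | 4-[(2S)-2-[2,6-dihydroxy-4-(hydroxymethyl)phenyl]-2-(3,5-dihydroxyphenyl)ethylidene]cyclohexa-2,5-dien-1-one | O=C1C=CC(=C[C@H](c2c(O)cc(CO)cc2O)c2cc(O)cc(O)c2)C=C1
F11 | step 12 | (2S,3S)-3-(3,5-dihydroxyphenyl)-6-(hydroxymethyl)-2-(4-hydroxyphenyl)-2,3-dihydro-1-benzofuran-4-ol | OCc1cc(O)c2c(c1)O[C@H](c1ccc(O)cc1)[C@H]2c1cc(O)cc(O)c1
A1 | alternative 1 | 4-[(2S,3S)-3-(3,5-dimethoxyphenyl)-6-(1,3-dioxolan-2-yl)-4-methoxy-2,3-dihydro-1-benzofuran-2-yl]phenyl trifluoromethanesulfonate | O1CCOC1c1cc(OC)c2c(c1)O[C@H](c1ccc(OS(=O)(=O)C(F)(F)F)cc1)[C@H]2c1cc(OC)cc(OC)c1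
A2 | alternative 1 | 4-[(2R,3R)-3-(3,5-dimethoxyphenyl)oxiran-2-yl]phenyl trifluoromethanesulfonate | O1[C@H](c2ccc(OS(=O)(=O)C(F)(F)F)cc2)[C@H]1c1cc(OC)cc(OC)c1
A3 | alternative 1 | 5-(1,3-dioxolan-2-yl)-3-methoxy-2-(trimethylsilyl)phenyl trifluoromethanesulfonate | COc1cc(C2OCCO2)cc(OS(=O)(=O)C(F)(F)F)c1[Si](C)(C)C
A4 | alternative 2 | 2-[(E)-2-(3,5-dimethoxyphenyl)ethenyl]-4,4,5,5-tetramethyl-1,3,2-dioxaborolane | COc1cc(/C=C/B2OC(C)(C)C(C)(C)O2)cc(OC)c1
A5 | alternative 2 | 4-methoxyphenyllithium | [Li]c1ccc(OC)cc1
A6 | alternative 2 | 2-chloro-4-(1,3-dioxolan-2-yl)-6-methoxyphenyl trifluoromethanesulfonate | COc1cc(C2OCCO2)cc(Cl)c1OS(=O)(=O)C(F)(F)F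
A7 | alternative 2 | 2-[(1S,2S)-2-[2-chloro-4-(1,3-dioxolan-2-yl)-6-methoxyphenyl]-2-(3,5-dimethoxyphenyl)-1-(4-methoxyphenyl)ethyl]-4,4,5,5-tetramethyl-1,3,2-dioxaborolane | CC1(C)OB(OC1(C)C)[C@H](c1ccc(OC)cc1)[C@H](c1c(Cl)cc(cc1OC)C1OCCO1)c1cc(OC)cc(OC)c1
A8 | alternative 3 | (2S,3S)-3-(3,5-dimethoxyphenyl)-2-(4-methoxyphenyl)-4-oxo-2,3-dihydro-4H-furo[3,2-c]pyran-6-carbaldehyde | O=CC1=CC2=C(C(=O)O1)[C@H](c1cc(OC)cc(OC)c1)[C@@H](c1ccc(OC)cc1)O2
A9 | alternative 3 | ethoxyethyne | C#COCC
A10 | alternative 3 | (2S,3S)-3-(3,5-dimethoxyphenyl)-4-ethoxy-2-(4-methoxyphenyl)-2,3-dihydro-1-benzofuran-6-carbaldehyde | O=Cc1cc(OCC)c2c(c1)O[C@H](c1ccc(OC)cc1)[C@H]2c1cc(OC)cc(OC)c1
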